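**Plan**

1. Ring numbering used here: C1 (olefinic C bearing the acyloxymethyl group), C2 (olefinic CH), C3 and C4 (CH2), C5/C6 (epoxide, C5 bears CH2OH), C7, C8 (CH bearing the 3-acetoxyprop-1-en-2-yl group), C9, C10 (CH–O-isobutyrate). Retrosynthetic cuts, in order: the epoxide oxygen (back to the trans C5=C6 olefin with its hydroxymethyl as directing group); the ring bond C2–C3 (open chain with an alkenyl iodide at C2 and a primary alkyl iodide at C3); the three ester C–O bonds; C1–C10 together with C2–I (aldehyde + ethyl propiolate + iodide); C5=C6 (Z-selective Horner–Wadsworth–Emmons); the C8–alkenyl bond (conjugate addition to 5,6-dihydro-2H-pyran-2-one).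
2. Forward: lactone 7 carries C7–C10 with C8 set. Its alcohol arm is extended to the C3–C6 trisubstituted olefin, its acyl arm to the C1/C2 iodoalkene and the C10 carbinol. Acylations and protecting-group exchange give di-iodide 37. The only carbocycle, the ten-membered ring, is closed last by C2–C3 coupling, then desilylation and epoxidation follow.
3. Stereochemistry: C8 from (S)-BINAP–rhodium 1,4-addition; C10 from an oxazaborolidinium-catalysed iodo-aldol (Baylis–Hillman type); both olefin geometries from stereoselective C=C constructions, retained in the coupling; the side chain from an Evans syn-aldol; the epoxide from L-(+)-tartrate Sharpless epoxidation on the exposed face of the ring olefin.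
4. Enabling feature: C2 is the β-carbon of a masked acrylate (C1 carries CH2O-acyl and the C10 carbinol), so a (Z)-β-iodoacrylate delivers it as a geometrically pure alkenyl iodide. C3 is an unfunctionalised primary carbon, insulated by C4 from the C5=C6 olefin, so it can be carried as a stable alkylzinc. Joining these two ends closes the cyclodeca-1,5-diene with both trans olefins already in place.

Key step: step 22

Remark: the facial sense of the two catalytic asymmetric steps (3 and 11) is assigned by analogy with simpler substrates; the mirror-image ligand or catalyst is used if the opposite sense is found.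

**Route**

Step 1
Reactants: 1 2,3-dibromoprop-1-ene; 2 (4-methoxyphenyl)methanol
Product: 3 1-{[(2-bromoprop-2-en-1-yl)oxy]methyl}-4-methoxybenzene
Conditions: NaH, THF, 0 °C to rt
Reagents that add atoms: none
Why: Williamson ether synthesis in which the alkoxide of 2 displaces the allylic bromide by SN2 while the alkenyl C–Br bond is inert.

Step 2
Reactants: 3 1-{[(2-bromoprop-2-en-1-yl)oxy]methyl}-4-methoxybenzene; 4 bis(pinacolato)diboron
Product: 5 2-{3-[(4-methoxybenzyl)oxy]prop-1-en-2-yl}-4,4,5,5-tetramethyl-1,3,2-dioxaborolane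
Conditions: PdCl2(PPh3)2 (3 mol %), PPh3 (6 mol %), KOPh, toluene, 50 °C
Reagents that add atoms: none
Why: Miyaura borylation of a 1-alkenyl bromide (oxidative addition of zerovalent palladium, then boryl transfer from 4 assisted by phenoxide), with KOPh chosen because it suppresses Suzuki homocoupling of the product.

Step 3
Reactants: 5 2-{3-[(4-methoxybenzyl)oxy]prop-1-en-2-yl}-4,4,5,5-tetramethyl-1,3,2-dioxaborolane; 6 5,6-dihydro-2H-pyran-2-one
Product: 7 (4S)-4-{3-[(4-methoxybenzyl)oxy]prop-1-en-2-yl}oxan-2-one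
Conditions: [Rh(OH)((S)-binap)]2 (2.5 mol %), 1,4-dioxane/H2O 10:1, 60 °C
Reagents that add atoms: none
Why: Hayashi–Miyaura asymmetric 1,4-addition in which the alkenyl–rhodium species (monovalent rhodium) inserts the lactone C=C on the face dictated by (S)-BINAP, which by analogy with aryl additions to 6 should set C4 as S (the future C8), the base-free medium keeping the lactone closed.

Step 4
Reactants: 7 (4S)-4-{3-[(4-methoxybenzyl)oxy]prop-1-en-2-yl}oxan-2-one; 8 N,O-dimethylhydroxylamine hydrochloride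
Product: 10 (3S)-5-hydroxy-N-methoxy-N-methyl-3-{3-[(4-methoxybenzyl)oxy]prop-1-en-2-yl}pentanamide, via aluminium amide 9 (not isolated)
Conditions: AlMe3, CH2Cl2, 0 °C to rt; then 1 M HCl
Reagents that add atoms: none
Why: Weinreb aminolysis of the δ-lactone by the aluminium amide opens the ring at the acyl carbon, so that the two CH2–C arms on the stereocentre emerge differentiated as a latent aldehyde and a free primary alcohol.

Step 5
Reactants: 10 (3S)-5-hydroxy-N-methoxy-N-methyl-3-{3-[(4-methoxybenzyl)oxy]prop-1-en-2-yl}pentanamide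
Product: 11 (3S)-N-methoxy-N-methyl-3-{3-[(4-methoxybenzyl)oxy]prop-1-en-2-yl}-5-oxopentanamide
Conditions: Dess–Martin periodinane, NaHCO3, CH2Cl2, 0 °C to rt
Reagents that add atoms: none
Why: Dess–Martin oxidation of the primary alcohol under buffered conditions should give the aldehyde without touching the PMB ether, and the stereocentre is β to both carbonyls and cannot epimerise.

Step 6
Reactants: 12 2-iodoethan-1-ol
Product: 13 triethyl(2-iodoethoxy)silane
Conditions: Et3SiCl, imidazole, CH2Cl2, 0 °C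
Reagents that add atoms: chlorotriethylsilane, CC[Si](Cl)(CC)CC
Why: Standard imidazole-promoted silylation gives a primary triethylsilyl ether that can later be removed in the presence of tert-butyldimethylsilyl ethers.

Step 7
Reactants: 13 triethyl(2-iodoethoxy)silane; 14 ethyl 2-[bis(2-methylphenoxy)phosphoryl]acetate
Product: 15 ethyl 2-[bis(2-methylphenoxy)phosphoryl]-4-[(triethylsilyl)oxy]butanoate (racemic)
Conditions: NaH, DMF, 0 °C to rt
Reagents that add atoms: none
Why: C-alkylation of the doubly stabilised phosphonoacetate anion with the primary iodide (the usual preparation of α-substituted Ando reagents) installs the future C3–C4 unit.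

Step 8
Reactants: 11 (3S)-N-methoxy-N-methyl-3-{3-[(4-methoxybenzyl)oxy]prop-1-en-2-yl}-5-oxopentanamide; 15 ethyl 2-[bis(2-methylphenoxy)phosphoryl]-4-[(triethylsilyl)oxy]butanoate
Product: 16 ethyl (2Z,5S)-7-[methoxy(methyl)amino]-5-{3-[(4-methoxybenzyl)oxy]prop-1-en-2-yl}-7-oxo-2-{2-[(triethylsilyl)oxy]ethyl}hept-2-enoate
Conditions: NaH, THF, −78 to 0 °C
Reagents that add atoms: none
Why: Ando-modified Horner–Wadsworth–Emmons olefination, in which the diaryl phosphonate makes elimination from the kinetic adduct fast, so the ester ends cis to the aldehyde-derived chain (Z) and fixes the geometry that becomes the trans C5=C6 ring olefin.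

Step 9
Reactants: 16 ethyl (2Z,5S)-7-[methoxy(methyl)amino]-5-{3-[(4-methoxybenzyl)oxy]prop-1-en-2-yl}-7-oxo-2-{2-[(triethylsilyl)oxy]ethyl}hept-2-enoate
Product: 17 (3S,5Z)-6-(hydroxymethyl)-3-{3-[(4-methoxybenzyl)oxy]prop-1-en-2-yl}-8-[(triethylsilyl)oxy]oct-5-enal
Conditions: i-Bu2AlH (4.5 equiv), CH2Cl2, −78 °C; aq. potassium sodium tartrate
Reagents that add atoms: none
Why: Hydride reduction with i-Bu2AlH takes the enoate to the allylic alcohol by 1,2-addition and the Weinreb amide to the aldehyde through the chelated hemiaminal, which collapses only on work-up.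

Step 10
Reactants: 17 (3S,5Z)-6-(hydroxymethyl)-3-{3-[(4-methoxybenzyl)oxy]prop-1-en-2-yl}-8-[(triethylsilyl)oxy]oct-5-enal
Product: 18 (3S,5Z)-6-({[tert-butyl(dimethyl)silyl]oxy}methyl)-3-{3-[(4-methoxybenzyl)oxy]prop-1-en-2-yl}-8-[(triethylsilyl)oxy]oct-5-enal
Conditions: t-BuMe2SiCl, imidazole, CH2Cl2, 0 °C
Reagents that add atoms: tert-butyl(chloro)dimethylsilane, CC(C)(C)[Si](C)(C)Cl
Why: Silylation masks the allylic alcohol that will direct the final epoxidation, and the enolisable aldehyde tolerates imidazole at 0 °C.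

Step 11
Reactants: 18 (3S,5Z)-6-({[tert-butyl(dimethyl)silyl]oxy}methyl)-3-{3-[(4-methoxybenzyl)oxy]prop-1-en-2-yl}-8-[(triethylsilyl)oxy]oct-5-enal; 19 ethyl prop-2-ynoate
Product: 22 ethyl (2Z,3S,5S,7Z)-8-({[tert-butyl(dimethyl)silyl]oxy}methyl)-3-hydroxy-2-(iodomethylidene)-5-{3-[(4-methoxybenzyl)oxy]prop-1-en-2-yl}-10-[(triethylsilyl)oxy]dec-7-enoate, via silyl iodoallenoate 20 (not isolated), via trimethylsilyl ether 21 (not isolated)
Conditions: Me3SiI (1.5 equiv), (R)-3,3-diphenyl-1-(2-methylphenyl)tetrahydro-1H,3H-pyrrolo[1,2-c][1,3,2]oxazaborole (20 mol %) activated with Tf2NH (20 mol %), CH2Cl2, −78 °C; then 1 M HCl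
Reagents that add atoms: iodotrimethylsilane, C[Si](C)(C)I
Why: Catalytic asymmetric β-iodo Morita–Baylis–Hillman (three-component iodo-aldol) reaction, in which Me3SiI adds to the propiolate to give iodoallenoate 20, whose Mukaiyama-type aldol with the oxazaborolidinium-bound aldehyde should set the carbinol as S under catalyst control and give the Z iodoacrylate (iodine cis to the ester) under kinetic control.

Step 12
Reactants: 22 ethyl (2Z,3S,5S,7Z)-8-({[tert-butyl(dimethyl)silyl]oxy}methyl)-3-hydroxy-2-(iodomethylidene)-5-{3-[(4-methoxybenzyl)oxy]prop-1-en-2-yl}-10-[(triethylsilyl)oxy]dec-7-enoate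
Product: 23 (2E,3S,5S,7Z)-8-({[tert-butyl(dimethyl)silyl]oxy}methyl)-2-(iodomethylidene)-5-{3-[(4-methoxybenzyl)oxy]prop-1-en-2-yl}-10-[(triethylsilyl)oxy]dec-7-ene-1,3-diol
Conditions: i-Bu2AlH (3.5 equiv), CH2Cl2, −78 °C; aq. potassium sodium tartrate
Reagents that add atoms: none
Why: 1,2-Reduction of the conjugated ester with i-Bu2AlH should give the primary allylic alcohol while the alkenyl iodide and its geometry are untouched at −78 °C.

Step 13
Reactants: 24 (4R)-4-benzyl-3-propanoyl-1,3-oxazolidin-2-one; 25 acetaldehyde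
Product: 28 (4R)-4-benzyl-3-[(2R,3S)-3-hydroxy-2-methylbutanoyl]-1,3-oxazolidin-2-one, via boron enolate 26 (not isolated), via boron aldolate 27 (not isolated)
Conditions: n-Bu2BOTf, Et3N, CH2Cl2, −78 to 0 °C; then pH 7 buffer, MeOH, 30% H2O2, 0 °C
Reagents that add atoms: none
Why: Evans syn-aldol reaction, in which the Z boron enolate reacts through a Zimmerman–Traxler chair with its dipole-minimised face set by the (R)-benzyl group, so the (2R,3S) syn adduct is expected.

Step 14
Reactants: 28 (4R)-4-benzyl-3-[(2R,3S)-3-hydroxy-2-methylbutanoyl]-1,3-oxazolidin-2-one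
Product: 29 (4R)-4-benzyl-3-[(2R,3S)-3-{[tert-butyl(dimethyl)silyl]oxy}-2-methylbutanoyl]-1,3-oxazolidin-2-one
Conditions: t-BuMe2SiOTf, 2,6-lutidine, CH2Cl2, −78 to 0 °C
Reagents that add atoms: tert-butyldimethylsilyl trifluoromethanesulfonate, CC(C)(C)[Si](C)(C)OS(=O)(=O)C(F)(F)F
Why: Silyl triflate silylation of the secondary aldol hydroxyl prevents retro-aldol cleavage in the next step and keeps this hydroxyl from competing in the later esterification.

Step 15
Reactants: 29 (4R)-4-benzyl-3-[(2R,3S)-3-{[tert-butyl(dimethyl)silyl]oxy}-2-methylbutanoyl]-1,3-oxazolidin-2-one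
Product: 30 (2R,3S)-3-{[tert-butyl(dimethyl)silyl]oxy}-2-methylbutanoic acid
Conditions: LiOH, 30% H2O2, THF/H2O 3:1, 0 °C; Na2SO3; then 1 M HCl
Reagents that add atoms: hydrogen peroxide, OO
Why: Hydroperoxide cleavage of the Evans imide attacks the exocyclic carbonyl selectively and releases the acid without epimerising the α-centre.

Step 16
Reactants: 23 (2E,3S,5S,7Z)-8-({[tert-butyl(dimethyl)silyl]oxy}methyl)-2-(iodomethylidene)-5-{3-[(4-methoxybenzyl)oxy]prop-1-en-2-yl}-10-[(triethylsilyl)oxy]dec-7-ene-1,3-diol; 30 (2R,3S)-3-{[tert-butyl(dimethyl)silyl]oxy}-2-methylbutanoic acid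
Product: 32 (2E,3S,5S,7Z)-8-({[tert-butyl(dimethyl)silyl]oxy}methyl)-3-hydroxy-2-(iodomethylidene)-5-{3-[(4-methoxybenzyl)oxy]prop-1-en-2-yl}-10-[(triethylsilyl)oxy]dec-7-en-1-yl (2R,3S)-3-{[tert-butyl(dimethyl)silyl]oxy}-2-methylbutanoate, via mixed anhydride 31 (not isolated)
Conditions: 2,4,6-Cl3C6H2COCl, Et3N, THF, rt; then 23, DMAP, toluene, −20 to 0 °C
Reagents that add atoms: none
Why: Yamaguchi esterification with one equivalent of the α-branched activated acid should acylate the primary allylic hydroxyl in preference to the hindered secondary one.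

Step 17
Reactants: 32 the primary mono-ester from step 16
Product: 33 (2E,3S,5S,7Z)-8-({[tert-butyl(dimethyl)silyl]oxy}methyl)-2-(iodomethylidene)-5-{3-[(4-methoxybenzyl)oxy]prop-1-en-2-yl}-3-[(2-methylpropanoyl)oxy]-10-[(triethylsilyl)oxy]dec-7-en-1-yl (2R,3S)-3-{[tert-butyl(dimethyl)silyl]oxy}-2-methylbutanoate
Conditions: (i-PrCO)2O, pyridine, DMAP (cat.), CH2Cl2, 0 °C to rt
Reagents that add atoms: 2-methylpropanoic anhydride, CC(C)C(=O)OC(=O)C(C)C
Why: DMAP-catalysed acylation of the remaining secondary allylic alcohol is fast enough to outrun 1,3-acyl migration of the neighbouring ester.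

Step 18
Reactants: 33 the PMB-protected diester from step 17
Product: 34 (2E,3S,5S,7Z)-8-({[tert-butyl(dimethyl)silyl]oxy}methyl)-5-(3-hydroxyprop-1-en-2-yl)-2-(iodomethylidene)-3-[(2-methylpropanoyl)oxy]-10-[(triethylsilyl)oxy]dec-7-en-1-yl (2R,3S)-3-{[tert-butyl(dimethyl)silyl]oxy}-2-methylbutanoate
Conditions: DDQ, CH2Cl2/pH 7 phosphate buffer 10:1, 0 °C
Reagents that add atoms: none
Why: Oxidative cleavage of the p-methoxybenzyl ether by DDQ (hydride abstraction, then hydrolysis of the oxocarbenium ion) is orthogonal to the silyl ethers, the esters and the alkenyl iodide under buffered conditions.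

Step 19
Reactants: 34 the allylic alcohol from step 18
Product: 35 (2E,3S,5S,7Z)-5-[3-(acetyloxy)prop-1-en-2-yl]-8-({[tert-butyl(dimethyl)silyl]oxy}methyl)-2-(iodomethylidene)-3-[(2-methylpropanoyl)oxy]-10-[(triethylsilyl)oxy]dec-7-en-1-yl (2R,3S)-3-{[tert-butyl(dimethyl)silyl]oxy}-2-methylbutanoate
Conditions: Ac2O, pyridine, DMAP (cat.), CH2Cl2, 0 °C
Reagents that add atoms: acetic anhydride, CC(=O)OC(C)=O
Why: Standard acetylation of the only free hydroxyl installs the allylic acetate of the target.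

Step 20
Reactants: 35 the acetate from step 19
Product: 36 (2E,3S,5S,7Z)-5-[3-(acetyloxy)prop-1-en-2-yl]-8-({[tert-butyl(dimethyl)silyl]oxy}methyl)-10-hydroxy-2-(iodomethylidene)-3-[(2-methylpropanoyl)oxy]dec-7-en-1-yl (2R,3S)-3-{[tert-butyl(dimethyl)silyl]oxy}-2-methylbutanoate
Conditions: PPTS (cat.), MeOH/CH2Cl2 1:1, 0 °C
Reagents that add atoms: none
Why: Acid-catalysed methanolysis cleaves the primary triethylsilyl ether much faster than the primary and secondary tert-butyldimethylsilyl ethers, and does not transesterify the acetate at 0 °C.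

Step 21
Reactants: 36 the primary alcohol from step 20
Product: 37 (2E,3S,5S,7Z)-5-[3-(acetyloxy)prop-1-en-2-yl]-8-({[tert-butyl(dimethyl)silyl]oxy}methyl)-10-iodo-2-(iodomethylidene)-3-[(2-methylpropanoyl)oxy]dec-7-en-1-yl (2R,3S)-3-{[tert-butyl(dimethyl)silyl]oxy}-2-methylbutanoate
Conditions: I2, PPh3, imidazole, CH2Cl2, 0 °C
Reagents that add atoms: iodine, [I][I]
Why: Appel-type (Garegg–Samuelsson) iodination converts the primary alcohol into the iodide by SN2 displacement of the alkoxyphosphonium ion without affecting esters, silyl ethers or the alkenyl iodide.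

Step 22
Reactants: 37 the di-iodide from step 21
Product: 39 [(1E,5Z,8S,10S)-8-[3-(acetyloxy)prop-1-en-2-yl]-5-({[tert-butyl(dimethyl)silyl]oxy}methyl)-10-[(2-methylpropanoyl)oxy]cyclodeca-1,5-dien-1-yl]methyl (2R,3S)-3-{[tert-butyl(dimethyl)silyl]oxy}-2-methylbutanoate (both ring olefins trans within the ring), via alkylzinc iodide 38 (not isolated)
Conditions: Zn dust (activated with BrCH2CH2Br and Me3SiCl), THF, 35 °C; then syringe-pump addition to Pd(PPh3)4 (15 mol %), THF, 40 °C, final concentration 1 mM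
Reagents that add atoms: none
Why: Zinc inserts into the primary C–I bond (the non-activated alkenyl iodide is inert to Zn in THF without LiCl) to give 38; zerovalent palladium then adds oxidatively to the alkenyl C–I bond with retention, the tethered alkylzinc transmetalates intramolecularly to an eleven-membered alkyl(alkenyl)palladacycle, and reductive elimination forges the C2(sp2)–C3(sp3) bond. The closest known reaction type is the Negishi alkyl–alkenyl cross-coupling, run here as a macrocyclisation under slow-addition pseudo-high dilution as in other palladium-mediated sp2–sp3 ring closures. It closes the single carbocycle, the ten-membered cyclodeca-1,5-diene, end to end by reductive elimination from the palladacycle, so no exo/endo choice and no olefin transposition arise. No stereocentre is created: the C1=C2 geometry is carried over with retention from the (E)-iodide (iodine trans to C10), which places C3 trans to C10 as the target requires, and C8 and C10 are untouched. The step needs cyclisation to beat oligomerisation and protodezincation, which dilution and the limited rotamers of a chain holding two trans-trisubstituted olefins and the C8 branch should secure; it also needs oxidative addition at the alkenyl iodide to beat ionisation of the three allylic esters, which the much faster insertion into the C–I bond at 40 °C should secure. β-Hydride elimination is disfavoured because the alkyl and alkenyl groups are held cis on palladium in the cyclic intermediate.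

Step 23
Reactants: 39 the bis-silylated macrocycle from step 22
Product: 40 [(1E,5Z,8S,10S)-8-[3-(acetyloxy)prop-1-en-2-yl]-5-(hydroxymethyl)-10-[(2-methylpropanoyl)oxy]cyclodeca-1,5-dien-1-yl]methyl (2R,3S)-3-hydroxy-2-methylbutanoate
Conditions: HF·pyridine, pyridine, THF, 0 °C to rt
Reagents that add atoms: none
Why: Fluoride-mediated desilylation with pyridine-buffered HF removes both tert-butyldimethylsilyl ethers without acid-triggered transannular cyclisation of the 1,5-diene or ester migration.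

Step 24
Reactants: 40 the macrocyclic diol from step 23
Product: 41 CNP0256542.1, the (5S,6R) trans-epoxide of 40 (C8 now R, C10 S, side chain 2R,3S)
Conditions: Ti(Oi-Pr)4 (20 mol %), L-(+)-diethyl tartrate (24 mol %), t-BuOOH, 4 Å molecular sieves, CH2Cl2, −20 °C
Reagents that add atoms: tert-butyl hydroperoxide, CC(C)(C)OO
Why: Katsuki–Sharpless asymmetric epoxidation, in which titanium binds only the C5 allylic alcohol (the other olefins carry no free allylic hydroxyl) and the L-(+)-tartrate complex delivers oxygen to the face that gives S at the hydroxymethyl-bearing carbon and R at C6, the same exposed face that peripheral attack on the trans ring olefin favours.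

**Compound list**

1 | 2,3-dibromoprop-1-ene | C=C(Br)CBr | starting material
2 | (4-methoxyphenyl)methanol | COc1ccc(CO)cc1 | starting material
3 | 1-{[(2-bromoprop-2-en-1-yl)oxy]methyl}-4-methoxybenzene | C=C(Br)COCc1ccc(OC)cc1 | intermediate
4 | bis(pinacolato)diboron | CC1(C)OB(OC1(C)C)B1OC(C)(C)C(C)(C)O1 | starting material
5 | 2-{3-[(4-methoxybenzyl)oxy]prop-1-en-2-yl}-4,4,5,5-tetramethyl-1,3,2-dioxaborolane | C=C(COCc1ccc(OC)cc1)B1OC(C)(C)C(C)(C)O1 | intermediate
6 | 5,6-dihydro-2H-pyran-2-one | O=C1C=CCCO1 | starting material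
7 | (4S)-4-{3-[(4-methoxybenzyl)oxy]prop-1-en-2-yl}oxan-2-one | O=C1C[C@@H](C(=C)COCc2ccc(OC)cc2)CCO1 | intermediate
8 | N,O-dimethylhydroxylamine hydrochloride | CNOC.Cl | starting material
9 | chloro(methyl)aluminium N-methoxy-N-methylamide | CON(C)[Al](C)Cl | intermediate
10 | (3S)-5-hydroxy-N-methoxy-N-methyl-3-{3-[(4-methoxybenzyl)oxy]prop-1-en-2-yl}pentanamide | CON(C)C(=O)C[C@@H](C(=C)COCc1ccc(OC)cc1)CCO | intermediate
11 | (3S)-N-methoxy-N-methyl-3-{3-[(4-methoxybenzyl)oxy]prop-1-en-2-yl}-5-oxopentanamide | CON(C)C(=O)C[C@@H](C(=C)COCc1ccc(OC)cc1)CC=O | intermediate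
12 | 2-iodoethan-1-ol | OCCI | starting material
13 | triethyl(2-iodoethoxy)silane | CC[Si](CC)(CC)OCCI | intermediate
14 | ethyl 2-[bis(2-methylphenoxy)phosphoryl]acetate | CCOC(=O)CP(=O)(Oc1ccccc1C)Oc1ccccc1C | starting material
15 | ethyl 2-[bis(2-methylphenoxy)phosphoryl]-4-[(triethylsilyl)oxy]butanoate (racemic) | CCOC(=O)C(CCO[Si](CC)(CC)CC)P(=O)(Oc1ccccc1C)Oc1ccccc1C | intermediate
16 | ethyl (2Z,5S)-7-[methoxy(methyl)amino]-5-{3-[(4-methoxybenzyl)oxy]prop-1-en-2-yl}-7-oxo-2-{2-[(triethylsilyl)oxy]ethyl}hept-2-enoate | CON(C)C(=O)C[C@@H](C(=C)COCc1ccc(OC)cc1)C/C=C(C(=O)OCC)/CCO[Si](CC)(CC)CC | intermediate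
17 | (3S,5Z)-6-(hydroxymethyl)-3-{3-[(4-methoxybenzyl)oxy]prop-1-en-2-yl}-8-[(triethylsilyl)oxy]oct-5-enal | O=CC[C@@H](C(=C)COCc1ccc(OC)cc1)C/C=C(CO)/CCO[Si](CC)(CC)CC | intermediate
18 | (3S,5Z)-6-({[tert-butyl(dimethyl)silyl]oxy}methyl)-3-{3-[(4-methoxybenzyl)oxy]prop-1-en-2-yl}-8-[(triethylsilyl)oxy]oct-5-enal | O=CC[C@@H](C(=C)COCc1ccc(OC)cc1)C/C=C(CO[Si](C)(C)C(C)(C)C)/CCO[Si](CC)(CC)CC | intermediate
19 | ethyl prop-2-ynoate | C#CC(=O)OCC | starting material
20 | [(1-ethoxy-3-iodopropa-1,2-dien-1-yl)oxy]trimethylsilane | CCOC(O[Si](C)(C)C)=C=CI | intermediate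
21 | trimethylsilyl ether of 22 | I/C=C(C(=O)OCC)/[C@@H](O[Si](C)(C)C)C[C@@H](C(=C)COCc1ccc(OC)cc1)C/C=C(CO[Si](C)(C)C(C)(C)C)/CCO[Si](CC)(CC)CC | intermediate
22 | ethyl (2Z,3S,5S,7Z)-8-({[tert-butyl(dimethyl)silyl]oxy}methyl)-3-hydroxy-2-(iodomethylidene)-5-{3-[(4-methoxybenzyl)oxy]prop-1-en-2-yl}-10-[(triethylsilyl)oxy]dec-7-enoate | I/C=C(C(=O)OCC)/[C@@H](O)C[C@@H](C(=C)COCc1ccc(OC)cc1)C/C=C(CO[Si](C)(C)C(C)(C)C)/CCO[Si](CC)(CC)CC | intermediate
23 | (2E,3S,5S,7Z)-8-({[tert-butyl(dimethyl)silyl]oxy}methyl)-2-(iodomethylidene)-5-{3-[(4-methoxybenzyl)oxy]prop-1-en-2-yl}-10-[(triethylsilyl)oxy]dec-7-ene-1,3-diol | I/C=C(CO)/[C@@H](O)C[C@@H](C(=C)COCc1ccc(OC)cc1)C/C=C(CO[Si](C)(C)C(C)(C)C)/CCO[Si](CC)(CC)CC | intermediate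
24 | (4R)-4-benzyl-3-propanoyl-1,3-oxazolidin-2-one | CCC(=O)N1C(=O)OC[C@H]1Cc1ccccc1 | starting material
25 | acetaldehyde | CC=O | starting material
26 | (Z)-dibutylboron enolate of 24 | C/C=C(\OB(CCCC)CCCC)N1C(=O)OC[C@H]1Cc1ccccc1 | intermediate
27 | dibutylboron aldolate of 28 | O=C([C@H](C)[C@H](C)OB(CCCC)CCCC)N1C(=O)OC[C@H]1Cc1ccccc1 | intermediate
28 | (4R)-4-benzyl-3-[(2R,3S)-3-hydroxy-2-methylbutanoyl]-1,3-oxazolidin-2-one | O=C([C@H](C)[C@H](C)O)N1C(=O)OC[C@H]1Cc1ccccc1 | intermediate
29 | (4R)-4-benzyl-3-[(2R,3S)-3-{[tert-butyl(dimethyl)silyl]oxy}-2-methylbutanoyl]-1,3-oxazolidin-2-one | O=C([C@H](C)[C@H](C)O[Si](C)(C)C(C)(C)C)N1C(=O)OC[C@H]1Cc1ccccc1 | intermediate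
30 | (2R,3S)-3-{[tert-butyl(dimethyl)silyl]oxy}-2-methylbutanoic acid | OC(=O)[C@H](C)[C@H](C)O[Si](C)(C)C(C)(C)C | intermediate
31 | mixed anhydride of 30 with 2,4,6-trichlorobenzoic acid | O=C(OC(=O)c1c(Cl)cc(Cl)cc1Cl)[C@H](C)[C@H](C)O[Si](C)(C)C(C)(C)C | intermediate
32 | (2E,3S,5S,7Z)-8-({[tert-butyl(dimethyl)silyl]oxy}methyl)-3-hydroxy-2-(iodomethylidene)-5-{3-[(4-methoxybenzyl)oxy]prop-1-en-2-yl}-10-[(triethylsilyl)oxy]dec-7-en-1-yl (2R,3S)-3-{[tert-butyl(dimethyl)silyl]oxy}-2-methylbutanoate | I/C=C(COC(=O)[C@H](C)[C@H](C)O[Si](C)(C)C(C)(C)C)/[C@@H](O)C[C@@H](C(=C)COCc1ccc(OC)cc1)C/C=C(CO[Si](C)(C)C(C)(C)C)/CCO[Si](CC)(CC)CC | intermediate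
33 | 3-O-(2-methylpropanoyl) derivative of 32 | I/C=C(COC(=O)[C@H](C)[C@H](C)O[Si](C)(C)C(C)(C)C)/[C@@H](OC(=O)C(C)C)C[C@@H](C(=C)COCc1ccc(OC)cc1)C/C=C(CO[Si](C)(C)C(C)(C)C)/CCO[Si](CC)(CC)CC | intermediate
34 | 33 without the 4-methoxybenzyl group (5-(3-hydroxyprop-1-en-2-yl)) | I/C=C(COC(=O)[C@H](C)[C@H](C)O[Si](C)(C)C(C)(C)C)/[C@@H](OC(=O)C(C)C)C[C@@H](C(=C)CO)C/C=C(CO[Si](C)(C)C(C)(C)C)/CCO[Si](CC)(CC)CC | intermediate
35 | acetate of 34 (5-[3-(acetyloxy)prop-1-en-2-yl]) | I/C=C(COC(=O)[C@H](C)[C@H](C)O[Si](C)(C)C(C)(C)C)/[C@@H](OC(=O)C(C)C)C[C@@H](C(=C)COC(C)=O)C/C=C(CO[Si](C)(C)C(C)(C)C)/CCO[Si](CC)(CC)CC | intermediate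
36 | 35 without the triethylsilyl group (10-hydroxy) | I/C=C(COC(=O)[C@H](C)[C@H](C)O[Si](C)(C)C(C)(C)C)/[C@@H](OC(=O)C(C)C)C[C@@H](C(=C)COC(C)=O)C/C=C(CO[Si](C)(C)C(C)(C)C)/CCO | intermediate
37 | (2E,3S,5S,7Z)-5-[3-(acetyloxy)prop-1-en-2-yl]-8-({[tert-butyl(dimethyl)silyl]oxy}methyl)-10-iodo-2-(iodomethylidene)-3-[(2-methylpropanoyl)oxy]dec-7-en-1-yl (2R,3S)-3-{[tert-butyl(dimethyl)silyl]oxy}-2-methylbutanoate | I/C=C(COC(=O)[C@H](C)[C@H](C)O[Si](C)(C)C(C)(C)C)/[C@@H](OC(=O)C(C)C)C[C@@H](C(=C)COC(C)=O)C/C=C(CO[Si](C)(C)C(C)(C)C)/CCI | intermediate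
38 | 10-(iodozincio) analogue of 37 | I/C=C(COC(=O)[C@H](C)[C@H](C)O[Si](C)(C)C(C)(C)C)/[C@@H](OC(=O)C(C)C)C[C@@H](C(=C)COC(C)=O)C/C=C(CO[Si](C)(C)C(C)(C)C)/CC[Zn]I | intermediate
39 | [(1E,5Z,8S,10S)-8-[3-(acetyloxy)prop-1-en-2-yl]-5-({[tert-butyl(dimethyl)silyl]oxy}methyl)-10-[(2-methylpropanoyl)oxy]cyclodeca-1,5-dien-1-yl]methyl (2R,3S)-3-{[tert-butyl(dimethyl)silyl]oxy}-2-methylbutanoate | C=C(COC(C)=O)[C@@H]1C[C@H](OC(=O)C(C)C)/C(COC(=O)[C@H](C)[C@H](C)O[Si](C)(C)C(C)(C)C)=C/CC/C(CO[Si](C)(C)C(C)(C)C)=C/C1 | intermediate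
40 | [(1E,5Z,8S,10S)-8-[3-(acetyloxy)prop-1-en-2-yl]-5-(hydroxymethyl)-10-[(2-methylpropanoyl)oxy]cyclodeca-1,5-dien-1-yl]methyl (2R,3S)-3-hydroxy-2-methylbutanoate | C=C(COC(C)=O)[C@@H]1C[C@H](OC(=O)C(C)C)/C(COC(=O)[C@H](C)[C@H](C)O)=C/CC/C(CO)=C/C1 | intermediate
41 | CNP0256542.1, the (5S,6R) trans-epoxide of 40 | C=C(COC(C)=O)[C@@H]1C[C@H](OC(=O)C(C)C)/C(COC(=O)[C@H](C)[C@H](C)O)=C/CC[C@@]2(CO)O[C@@H]2C1 | target

**Step count**

Total: 24 steps. Longest linear sequence: 19 steps (steps 1–5, 8–12, 16–24).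

**Steps most likely to fail**

Step 22 (ring closure). The strained ten-membered ring may form too slowly, so that intermolecular coupling (oligomerisation), protodezincation or β-hydride elimination of the alkylpalladium intermediate, or ionisation of the allylic esters by zerovalent palladium takes over. The fallback closes the ring on a chain in which the C5=C6 olefin is already an epoxide, a tactic known to ease germacrane-type ring closures because two sp3 carbons replace one trans olefin. It sets out from 37. HF·pyridine/pyridine should remove both silyl groups to give the acyclic diol F4. Sharpless epoxidation (Ti(Oi-Pr)4, L-(+)-diethyl tartrate, t-BuOOH, −20 °C), here purely reagent-controlled, should give the epoxy diol F5. Et3SiOTf/2,6-lutidine should give the bis(triethylsilyl) ether F6. Zinc insertion as in step 22 should give the alkylzinc iodide F7, and slow addition to Pd(PPh3)4 should close the ring to the epoxy macrocycle F8. HF·pyridine then returns to the route at 41.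

Step 3 (alkenyl transfer to the lactone). The 2-rhodio-allyl ether may lose its β-alkoxy group (escape of the alkenyl unit as allene), or the 1,1-disubstituted alkenyl–rhodium may insert sluggishly, eroding conversion and enantioselectivity. The fallback installs the carbon skeleton first and the oxygen afterwards. It sets out from 6. The same rhodium/(S)-BINAP addition with commercial isopropenylboronic acid pinacol ester, which has no β-oxygen, should give (4S)-4-(prop-1-en-2-yl)oxan-2-one F1. Ene-type allylic chlorination of this single olefin (Ca(OCl)2, solid CO2, CH2Cl2/H2O, 0 °C) should give (4S)-4-(3-chloroprop-1-en-2-yl)oxan-2-one F2. Etherification with 2 under neutral conditions (Ag2O, Bu4NI cat., CH2Cl2) returns to the route at 7; the intermediate allyl cation is symmetrical, so no regiochemical issue arises.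

Step 11 (iodo-aldol). Catalyst control may be poor with this branched, polyoxygenated aldehyde because the ether oxygens compete for the boron Lewis acid; the activated aldehyde may undergo a carbonyl-ene cyclisation onto the trisubstituted olefin; or Me3SiI may cleave the benzyl-type or silyl ethers. The fallback moves the stereocontrol from the catalyst to a covalently bound auxiliary and drops the strong Lewis acid. It sets out from 18. The MgI2-promoted iodo-aldol with menthyl propiolate (enantiomer chosen for the S configuration of the new carbinol; CH2Cl2, 0 °C) should give the menthyl ester F3 as the Z iodoacrylate. Its C3 epimers are diastereomers and can be separated by chromatography if the auxiliary bias is modest. Reduction with i-Bu2AlH as in step 12 returns to the route at 23.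

**Further compounds**

F1 | step 3 | (4S)-4-(prop-1-en-2-yl)oxan-2-one | O=C1C[C@@H](C(C)=C)CCO1
F2 | step 3 | (4S)-4-(3-chloroprop-1-en-2-yl)oxan-2-one | O=C1C[C@@H](C(=C)CCl)CCO1
F3 | step 11 | menthyl ester analogue of 22 (configuration of the menthyl group not encoded in the SMILES) | I/C=C(C(=O)OC1CC(C)CCC1C(C)C)/[C@@H](O)C[C@@H](C(=C)COCc1ccc(OC)cc1)C/C=C(CO[Si](C)(C)C(C)(C)C)/CCO[Si](CC)(CC)CC
F4 | step 22 | bis-desilylated 37 (acyclic diol di-iodide) | I/C=C(COC(=O)[C@H](C)[C@H](C)O)/[C@@H](OC(=O)C(C)C)C[C@@H](C(=C)COC(C)=O)C/C=C(CO)/CCI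
F5 | step 22 | (S,R)-epoxide of F4 (acyclic epoxy diol di-iodide) | I/C=C(COC(=O)[C@H](C)[C@H](C)O)/[C@@H](OC(=O)C(C)C)C[C@@H](C(=C)COC(C)=O)C[C@H]1O[C@]1(CO)CCI
F6 | step 22 | bis(triethylsilyl) ether of F5 | I/C=C(COC(=O)[C@H](C)[C@H](C)O[Si](CC)(CC)CC)/[C@@H](OC(=O)C(C)C)C[C@@H](C(=C)COC(C)=O)C[C@H]1O[C@]1(CO[Si](CC)(CC)CC)CCI
F7 | step 22 | alkylzinc iodide from F6 | I/C=C(COC(=O)[C@H](C)[C@H](C)O[Si](CC)(CC)CC)/[C@@H](OC(=O)C(C)C)C[C@@H](C(=C)COC(C)=O)C[C@H]1O[C@]1(CO[Si](CC)(CC)CC)CC[Zn]I
F8 | step 22 | bis(triethylsilyl) ether of 41 | C=C(COC(C)=O)[C@@H]1C[C@H](OC(=O)C(C)C)/C(COC(=O)[C@H](C)[C@H](C)O[Si](CC)(CC)CC)=C/CC[C@@]2(CO[Si](CC)(CC)CC)O[C@@H]2C1
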